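**Assumption:** atom labels follow guaiane numbering (C3 ketone, C4=C5 enone with the methyl on C4, C1 ring-fusion CH, C10 CH–CH3, C8 CH–O, C7 CH bearing C11); the target is then (1R,7S,8R,10S).

## Retrosynthetic overview
1. The two esters are installed last on the 8,11-diol: 8-O-propionate first, then the tertiary 11-O-acetate.
2. Ring B (cyclopentenone, formed second): C4=C5 by intramolecular aldol condensation of a 1,4-diketone. Its 2-oxobutyl arm on C1 comes from C-alkylation of a cyclic β-keto ester with 1-bromobut-2-yne, decarboxylation and alkyne hydration.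
3. Ring A (cycloheptanone, formed first): C1–C5 by Dieckmann condensation of an acyclic methyl/tert-butyl diester.
4. Fragment union: C7–C8 by an intermolecular Evans syn-aldol between a pent-4-enoyl oxazolidinone (C5, C6, C7, C11) and an aldehyde from desymmetrised 3-methylglutarate (C8, C9, C10, C1); this sets C7 and C8.
5. The C11 carbinol comes from the aldol carbonyl (Weinreb amide, two MeMgBr additions); C1 is set by equilibration.

## Route

Step 1
Reactants: 1 dimethyl 3-methylpentanedioate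
Product: 2 (R)-5-methoxy-3-methyl-5-oxopentanoic acid
Conditions: pig liver esterase, phosphate buffer (pH 7), 20% MeOH, −10 °C
Reagents that add atoms: water, O
Why: Enzymatic desymmetrisation (enantiotopic-group-selective ester hydrolysis) of the prochiral diester gives the (R)-half-ester and so fixes the future C10 centre.

Step 2
Reactants: 2 (R)-5-methoxy-3-methyl-5-oxopentanoic acid
Product: 3 1-tert-butyl 5-methyl (S)-3-methylpentanedioate
Conditions: isobutene (excess), H2SO4 (cat.), CH2Cl2, sealed vessel, rt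
Reagents that add atoms: 2-methylpropene, C=C(C)C
Why: Acid-catalysed addition of the carboxylic acid to isobutene gives the tert-butyl ester and differentiates the two termini without touching the stereocentre (the descriptor changes only through CIP priority).

Step 3
Reactants: 3 1-tert-butyl 5-methyl (S)-3-methylpentanedioate
Product: 4 tert-butyl (S)-5-hydroxy-3-methylpentanoate
Conditions: LiBH4 (1.5 equiv), THF, 0 °C → rt
Reagents that add atoms: none
Why: Chemoselective borohydride reduction, because LiBH4 reduces the methyl ester much faster than the hindered tert-butyl ester.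

Step 4
Reactants: 4 tert-butyl (S)-5-hydroxy-3-methylpentanoate
Product: 5 tert-butyl (S)-3-methyl-5-oxopentanoate
Conditions: TEMPO (10 mol %), PhI(OAc)2 (1.1 equiv), CH2Cl2, rt
Reagents that add atoms: none
Why: Oxoammonium (TEMPO) oxidation stops cleanly at the aldehyde and leaves the β-stereocentre and the tert-butyl ester alone.

Step 5
Reactants: 6 (S)-4-benzyloxazolidin-2-one; 7 pent-4-enoyl chloride
Product: 8 (S)-4-benzyl-3-(pent-4-enoyl)oxazolidin-2-one
Conditions: Et3N, DMAP (10 mol %), CH2Cl2, 0 °C → rt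
Reagents that add atoms: none
Why: DMAP-catalysed N-acylation of the Evans auxiliary with an acid chloride is a standard, high-yielding imide formation.

Step 6
Reactants: 8 (S)-4-benzyl-3-(pent-4-enoyl)oxazolidin-2-one; 5 tert-butyl (S)-3-methyl-5-oxopentanoate
Product: 11 tert-butyl (3S,5R,6S)-6-[(S)-4-benzyl-2-oxooxazolidine-3-carbonyl]-5-hydroxy-3-methylnon-8-enoate, via boron enolate 9 (not isolated), via boron aldolate 10 (not isolated)
Conditions: Bu2BOTf, i-Pr2NEt, CH2Cl2, −78 → 0 °C; then 5, −78 → 0 °C; then pH 7 buffer, MeOH, 30% H2O2, 0 °C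
Reagents that add atoms: none
Why: Evans syn-aldol reaction, in which the (Z)-boron enolate reacts through a Zimmerman–Traxler chair and the (S)-benzyl auxiliary dictates the enolate face, giving the 7S,8R syn pair, while C10 is carried in from 5.

Step 7
Reactants: 11 tert-butyl (3S,5R,6S)-6-[(S)-4-benzyl-2-oxooxazolidine-3-carbonyl]-5-hydroxy-3-methylnon-8-enoate
Product: 12 tert-butyl (3S,5R,6S)-5-hydroxy-6-[methoxy(methyl)carbamoyl]-3-methylnon-8-enoate
Conditions: MeNH(OMe)·HCl, AlMe3, CH2Cl2, −15 → 0 °C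
Reagents that add atoms: N,O-dimethylhydroxylamine hydrochloride, CNOC.Cl
Why: Weinreb transamination with the aluminium amide is directed by the free β-hydroxyl to the exocyclic imide carbonyl and releases the auxiliary without epimerising C7.

Step 8
Reactants: 12 tert-butyl (3S,5R,6S)-5-hydroxy-6-[methoxy(methyl)carbamoyl]-3-methylnon-8-enoate
Product: 14 tert-butyl (3S,5R,6S)-6-acetyl-5-hydroxy-3-methylnon-8-enoate, via magnesium hemiaminal chelate 13 (not isolated)
Conditions: MeMgBr (3.5 equiv), THF, −20 → 0 °C; aq. NH4Cl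
Reagents that add atoms: methylmagnesium bromide, C[Mg]Br
Why: Weinreb ketone synthesis, where the stable chelated tetrahedral adduct prevents over-addition and the tert-butyl ester is inert at this temperature.

Step 9
Reactants: 14 tert-butyl (3S,5R,6S)-6-acetyl-5-hydroxy-3-methylnon-8-enoate
Product: 15 tert-butyl (3S,5R,6S)-5-hydroxy-6-(2-hydroxypropan-2-yl)-3-methylnon-8-enoate
Conditions: MeMgBr (4 equiv), THF, −78 → −20 °C; aq. NH4Cl
Reagents that add atoms: methylmagnesium bromide, C[Mg]Br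
Why: Grignard addition to the methyl ketone creates the C11 carbinol with no new stereocentre, and the low temperature suppresses retro-aldol and attack on the tert-butyl ester.

Step 10
Reactants: 15 tert-butyl (3S,5R,6S)-5-hydroxy-6-(2-hydroxypropan-2-yl)-3-methylnon-8-enoate
Product: 16 tert-butyl (3S)-4-[(4R,5S)-2,2-di-tert-butyl-6,6-dimethyl-5-(prop-2-en-1-yl)-1,3,2-dioxasilinan-4-yl]-3-methylbutanoate
Conditions: t-Bu2Si(OTf)2, 2,6-lutidine, CH2Cl2, 0 °C → rt
Reagents that add atoms: di-tert-butylsilyl bis(trifluoromethanesulfonate), CC(C)(C)[Si](OS(=O)(=O)C(F)(F)F)(OS(=O)(=O)C(F)(F)F)C(C)(C)C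
Why: Cyclic silylene formation protects the secondary and tertiary hydroxyls of the 1,3-diol in one operation, the second Si–O bond closing intramolecularly.

Step 11
Reactants: 16 tert-butyl (3S)-4-[(4R,5S)-2,2-di-tert-butyl-6,6-dimethyl-5-(prop-2-en-1-yl)-1,3,2-dioxasilinan-4-yl]-3-methylbutanoate
Product: 18 tert-butyl (3S)-4-[(4R,5S)-2,2-di-tert-butyl-6,6-dimethyl-5-(2-oxoethyl)-1,3,2-dioxasilinan-4-yl]-3-methylbutanoate, via secondary ozonide 17 (not isolated)
Conditions: O3, CH2Cl2, −78 °C; then PPh3, −78 °C → rt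
Reagents that add atoms: ozone, [O-][O+]=O
Why: Ozonolysis (Criegee mechanism) with reductive work-up cleaves the only alkene to the C5 aldehyde.

Step 12
Reactants: 18 tert-butyl (3S)-4-[(4R,5S)-2,2-di-tert-butyl-6,6-dimethyl-5-(2-oxoethyl)-1,3,2-dioxasilinan-4-yl]-3-methylbutanoate
Product: 19 tert-butyl (3S)-4-[(4R,5S)-2,2-di-tert-butyl-5-(carboxymethyl)-6,6-dimethyl-1,3,2-dioxasilinan-4-yl]-3-methylbutanoate
Conditions: NaClO2, NaH2PO4, 2-methylbut-2-ene, t-BuOH/H2O, rt
Reagents that add atoms: sodium chlorite, [Na+].[O-]Cl=O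
Why: Pinnick oxidation converts the aldehyde to the acid under buffered conditions that spare the silylene and the tert-butyl ester.

Step 13
Reactants: 19 tert-butyl (3S)-4-[(4R,5S)-2,2-di-tert-butyl-5-(carboxymethyl)-6,6-dimethyl-1,3,2-dioxasilinan-4-yl]-3-methylbutanoate
Product: 20 tert-butyl (3S)-4-[(4R,5S)-2,2-di-tert-butyl-5-(2-methoxy-2-oxoethyl)-6,6-dimethyl-1,3,2-dioxasilinan-4-yl]-3-methylbutanoate
Conditions: MeI, K2CO3, DMF, rt
Reagents that add atoms: iodomethane, CI
Why: SN2 O-alkylation of the carboxylate gives the methyl ester, the electrophilic partner for the ring closure.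

Step 14
Reactants: 20 tert-butyl (3S)-4-[(4R,5S)-2,2-di-tert-butyl-5-(2-methoxy-2-oxoethyl)-6,6-dimethyl-1,3,2-dioxasilinan-4-yl]-3-methylbutanoate
Product: 21 silylene-protected cycloheptanone β-keto ester (7S,8R,10S; C5 ketone; tert-butoxycarbonyl on C1 as epimer mixture; O8 and O11 bridged by di-tert-butylsilylene)
Conditions: LiHMDS (2.5 equiv), THF (0.01 M), −78 → 0 °C; AcOH
Reagents that add atoms: none
Why: Dieckmann condensation in which only the C1 enolate can cyclise productively onto the C5 methyl ester, because a tert-butyl ester is a very poor acyl acceptor, so ring A forms with the ketone at C5 and the activating ester on C1.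

Step 15
Reactants: 21 silylene-protected cycloheptanone β-keto ester; 22 1-bromobut-2-yne
Product: 23 C1-(but-2-ynyl) β-keto ester (7S,8R,10S; quaternary C1 whose configuration is inconsequential)
Conditions: K2CO3, acetone, reflux
Reagents that add atoms: none
Why: SN2 C-alkylation of the stabilised β-keto ester enolate with a reactive propargylic bromide puts the four-carbon arm regiospecifically on C1.

Step 16
Reactants: 23 C1-(but-2-ynyl) β-keto ester
Product: 26 (1R,7S,8R,10S)-1-(but-2-ynyl) silylene-protected cycloheptanone (C1 epimer mixture; the 1R epimer is drawn), via trimethylsilyl ester 24 (not isolated), via β-keto acid 25 (not isolated)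
Conditions: TMSOTf, 2,6-lutidine, CH2Cl2, 0 °C → rt; then aq. citric acid, THF; toluene, 80 °C
Reagents that add atoms: none
Why: Silyl triflate-mediated tert-butyl ester cleavage under buffered conditions followed by β-keto acid decarboxylation removes the activating group and leaves C1 as an epimerisable CH.

Step 17
Reactants: 26 (1R,7S,8R,10S)-1-(but-2-ynyl) silylene-protected cycloheptanone
Product: 27 (1R,7S,8R,10S)-1-(2-oxobutyl) silylene-protected cycloheptanone (1,4-diketone)
Conditions: Ph3PAuNTf2 (3 mol %), H2O (5 equiv), 1,4-dioxane, 50 °C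
Reagents that add atoms: water, O
Why: Gold-catalysed alkyne hydration proceeds with 5-exo participation of the C5 carbonyl oxygen, so the new ketone lands on C3 and a 1,4-diketone results.

Step 18
Reactants: 27 (1R,7S,8R,10S)-1-(2-oxobutyl) silylene-protected cycloheptanone
Product: 29 silylene-protected (1R,7S,8R,10S)-8,11-dihydroxyguai-4-en-3-one, via β-hydroxy ketone 28 (not isolated)
Conditions: KOt-Bu (0.5 equiv), t-BuOH/THF, rt → 40 °C
Reagents that add atoms: none
Why: Intramolecular aldol condensation (C4 onto the C5 ketone, then E1cB dehydration) closes ring B as the tetrasubstituted enone, while epimerisable C1 settles under thermodynamic control with the C1–C2 bond trans to the C10 methyl (1R); the minor epimer is separated and re-equilibrated.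

Step 19
Reactants: 29 silylene-protected (1R,7S,8R,10S)-8,11-dihydroxyguai-4-en-3-one
Product: 30 (1R,7S,8R,10S)-8,11-dihydroxyguai-4-en-3-one
Conditions: HF·pyridine, THF/pyridine, 0 °C → rt
Reagents that add atoms: none
Why: Fluoride-driven desilylation (strong Si–F bond) frees both hydroxyls without affecting the enone.

Step 20
Reactants: 30 (1R,7S,8R,10S)-8,11-dihydroxyguai-4-en-3-one
Product: 31 (1R,7S,8R,10S)-11-hydroxy-3-oxoguai-4-en-8-yl propanoate
Conditions: (EtCO)2O, pyridine, DMAP (5 mol %), CH2Cl2, 0 °C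
Reagents that add atoms: propanoic anhydride, CCC(=O)OC(=O)CC
Why: Nucleophilic-catalysis acylation is selective for the secondary 8-hydroxyl because the tertiary 11-hydroxyl reacts far more slowly.

Step 21
Reactants: 31 (1R,7S,8R,10S)-11-hydroxy-3-oxoguai-4-en-8-yl propanoate
Product: 32 (1R,7S,8R,10S)-11-acetoxy-3-oxoguai-4-en-8-yl propanoate
Conditions: Ac2O, DMAP (1 equiv), Et3N, CH2Cl2, rt → 40 °C
Reagents that add atoms: acetic anhydride, CC(=O)OC(C)=O
Why: Steglich-type acylation with stoichiometric DMAP acetylates the remaining tertiary alcohol and completes the target with all four stereocentres unchanged.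

## Compound list
1 | dimethyl 3-methylpentanedioate | COC(=O)CC(C)CC(=O)OC | starting material
2 | (R)-5-methoxy-3-methyl-5-oxopentanoic acid | COC(=O)C[C@H](C)CC(=O)O | intermediate
3 | 1-tert-butyl 5-methyl (S)-3-methylpentanedioate | COC(=O)C[C@H](C)CC(=O)OC(C)(C)C | intermediate
4 | tert-butyl (S)-5-hydroxy-3-methylpentanoate | OCC[C@H](C)CC(=O)OC(C)(C)C | intermediate
5 | tert-butyl (S)-3-methyl-5-oxopentanoate | O=CC[C@H](C)CC(=O)OC(C)(C)C | intermediate
6 | (S)-4-benzyloxazolidin-2-one | O=C1N[C@@H](Cc2ccccc2)CO1 | starting material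
7 | pent-4-enoyl chloride | C=CCCC(Cl)=O | starting material
8 | (S)-4-benzyl-3-(pent-4-enoyl)oxazolidin-2-one | C=CCCC(=O)N1[C@@H](Cc2ccccc2)COC1=O | intermediate
9 | (Z)-dibutylboron enolate of 8 | CCCCB(CCCC)O/C(=C\CC=C)N1[C@@H](Cc2ccccc2)COC1=O | intermediate (not isolated)
10 | O-dibutylboryl aldolate of 11 | O=C(N1[C@@H](Cc2ccccc2)COC1=O)[C@@H](CC=C)[C@H](OB(CCCC)CCCC)C[C@H](C)CC(=O)OC(C)(C)C | intermediate (not isolated)
11 | tert-butyl (3S,5R,6S)-6-[(S)-4-benzyl-2-oxooxazolidine-3-carbonyl]-5-hydroxy-3-methylnon-8-enoate | O=C(N1[C@@H](Cc2ccccc2)COC1=O)[C@@H](CC=C)[C@H](O)C[C@H](C)CC(=O)OC(C)(C)C | intermediate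
12 | tert-butyl (3S,5R,6S)-5-hydroxy-6-[methoxy(methyl)carbamoyl]-3-methylnon-8-enoate | CON(C)C(=O)[C@@H](CC=C)[C@H](O)C[C@H](C)CC(=O)OC(C)(C)C | intermediate
13 | bis(bromomagnesium) hemiaminal chelate from 12 and MeMgBr | CC(O[Mg]Br)(N(C)OC)[C@@H](CC=C)[C@H](O[Mg]Br)C[C@H](C)CC(=O)OC(C)(C)C | intermediate (not isolated)
14 | tert-butyl (3S,5R,6S)-6-acetyl-5-hydroxy-3-methylnon-8-enoate | CC(=O)[C@@H](CC=C)[C@H](O)C[C@H](C)CC(=O)OC(C)(C)C | intermediate
15 | tert-butyl (3S,5R,6S)-5-hydroxy-6-(2-hydroxypropan-2-yl)-3-methylnon-8-enoate | CC(C)(O)[C@@H](CC=C)[C@H](O)C[C@H](C)CC(=O)OC(C)(C)C | intermediate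
16 | tert-butyl (3S)-4-[(4R,5S)-2,2-di-tert-butyl-6,6-dimethyl-5-(prop-2-en-1-yl)-1,3,2-dioxasilinan-4-yl]-3-methylbutanoate | CC1(C)O[Si](C(C)(C)C)(C(C)(C)C)O[C@H](C[C@H](C)CC(=O)OC(C)(C)C)[C@@H]1CC=C | intermediate
17 | secondary ozonide (1,2,4-trioxolane) of 16 | CC1(C)O[Si](C(C)(C)C)(C(C)(C)C)O[C@H](C[C@H](C)CC(=O)OC(C)(C)C)[C@@H]1CC2OCOO2 | intermediate (not isolated)
18 | tert-butyl (3S)-4-[(4R,5S)-2,2-di-tert-butyl-6,6-dimethyl-5-(2-oxoethyl)-1,3,2-dioxasilinan-4-yl]-3-methylbutanoate | CC1(C)O[Si](C(C)(C)C)(C(C)(C)C)O[C@H](C[C@H](C)CC(=O)OC(C)(C)C)[C@@H]1CC=O | intermediate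
19 | tert-butyl (3S)-4-[(4R,5S)-2,2-di-tert-butyl-5-(carboxymethyl)-6,6-dimethyl-1,3,2-dioxasilinan-4-yl]-3-methylbutanoate | CC1(C)O[Si](C(C)(C)C)(C(C)(C)C)O[C@H](C[C@H](C)CC(=O)OC(C)(C)C)[C@@H]1CC(=O)O | intermediate
20 | tert-butyl (3S)-4-[(4R,5S)-2,2-di-tert-butyl-5-(2-methoxy-2-oxoethyl)-6,6-dimethyl-1,3,2-dioxasilinan-4-yl]-3-methylbutanoate | CC1(C)O[Si](C(C)(C)C)(C(C)(C)C)O[C@H](C[C@H](C)CC(=O)OC(C)(C)C)[C@@H]1CC(=O)OC | intermediate
21 | silylene-protected cycloheptanone β-keto ester (7S,8R,10S; C5 ketone; CO2t-Bu on C1, both epimers; Si(t-Bu)2 bridging O8 and O11) | CC1(C)O[Si](C(C)(C)C)(C(C)(C)C)O[C@@H]2C[C@H](C)C(C(=O)OC(C)(C)C)C(=O)C[C@H]12 | intermediate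
22 | 1-bromobut-2-yne | CC#CCBr | starting material
23 | C1-(but-2-ynyl) β-keto ester (7S,8R,10S; quaternary C1 unassigned) | CC1(C)O[Si](C(C)(C)C)(C(C)(C)C)O[C@@H]2C[C@H](C)C(CC#CC)(C(=O)OC(C)(C)C)C(=O)C[C@H]12 | intermediate
24 | trimethylsilyl ester corresponding to 23 | CC1(C)O[Si](C(C)(C)C)(C(C)(C)C)O[C@@H]2C[C@H](C)C(CC#CC)(C(=O)O[Si](C)(C)C)C(=O)C[C@H]12 | intermediate (not isolated)
25 | β-keto acid corresponding to 23 | CC1(C)O[Si](C(C)(C)C)(C(C)(C)C)O[C@@H]2C[C@H](C)C(CC#CC)(C(=O)O)C(=O)C[C@H]12 | intermediate (not isolated)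
26 | (1R,7S,8R,10S)-1-(but-2-ynyl) silylene-protected cycloheptanone (C5 ketone; obtained as C1 epimer mixture) | CC1(C)O[Si](C(C)(C)C)(C(C)(C)C)O[C@@H]2C[C@H](C)[C@@H](CC#CC)C(=O)C[C@H]12 | intermediate
27 | (1R,7S,8R,10S)-1-(2-oxobutyl) silylene-protected cycloheptanone (1,4-diketone) | CC1(C)O[Si](C(C)(C)C)(C(C)(C)C)O[C@@H]2C[C@H](C)[C@@H](CC(=O)CC)C(=O)C[C@H]12 | intermediate
28 | bicyclic β-hydroxy ketone (5-hydroxy-guaian-3-one, silylene-protected; C4 and C5 unassigned) | CC1(C)O[Si](C(C)(C)C)(C(C)(C)C)O[C@@H]2C[C@H](C)[C@H]3CC(=O)C(C)C3(O)C[C@H]12 | intermediate (not isolated)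
29 | silylene-protected (1R,7S,8R,10S)-8,11-dihydroxyguai-4-en-3-one | CC1(C)O[Si](C(C)(C)C)(C(C)(C)C)O[C@@H]2C[C@H](C)[C@H]3CC(=O)C(C)=C3C[C@H]12 | intermediate
30 | (1R,7S,8R,10S)-8,11-dihydroxyguai-4-en-3-one | O[C@@H]1C[C@H](C)[C@H]2CC(=O)C(C)=C2C[C@@H]1C(C)(C)O | intermediate
31 | (1R,7S,8R,10S)-11-hydroxy-3-oxoguai-4-en-8-yl propanoate | CCC(=O)O[C@@H]1C[C@H](C)[C@H]2CC(=O)C(C)=C2C[C@@H]1C(C)(C)O | intermediate
32 | (1R,7S,8R,10S)-11-acetoxy-3-oxoguai-4-en-8-yl propanoate | CCC(=O)O[C@@H]1C[C@H](C)[C@H]2CC(=O)C(C)=C2C[C@@H]1C(C)(C)OC(C)=O | target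

## Totals and risks
Total steps: 21. Longest linear sequence: 20 steps (steps 1–4, then 6–21).

**Risk 1 – step 14 (Dieckmann closure of the seven-membered ring).** Oligomerisation or sluggish closure is possible. The fallback sets out from 16, where the tert-butyl ester is the only enolisable carbonyl, and comes back at 21. LDA then CBr4 at −78 °C gives the α-bromo ester F1. Ozonolysis passes through the ozonide F2 and, after PPh3, gives the bromo aldehyde F3. SmI2 in THF at −78 °C under high dilution closes ring A by an intramolecular Reformatsky reaction to the cyclic β-hydroxy ester F4. Dess–Martin oxidation of F4 gives β-keto ester 21.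

**Risk 2 – step 15 (C-alkylation at the hindered C1 next to the C10 methyl).** The fallback sets out from 21 and comes back at 27, bypassing steps 15–17. Commercial 2-nitrobutan-1-ol is dehydrated with phthalic anhydride to 2-nitrobut-1-ene F5. Amine-catalysed Michael addition of 21 to it (cat. Et3N, THF) gives the quaternary nitro ester F6. TMSOTf/2,6-lutidine converts this to the trimethylsilyl ester F7, aqueous work-up gives the β-keto acid F8, and warming decarboxylates it to the nitro ketone F9. A McMurry–Nef reaction (NaOMe, then aqueous TiCl3 buffered with NH4OAc) turns the secondary nitro group into the C3 ketone and delivers 1,4-diketone 27.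

**Risk 3 – step 21 (acetylation of the hindered tertiary alcohol).** Slow reaction, elimination or acyl scrambling are possible. The fallback sets out from diol 30 and comes back at 32, replacing steps 20 and 21. Triethyl orthoacetate with catalytic PPTS gives the cyclic orthoacetate F10 across O8 and O11. Mild aqueous acetic acid opens it kinetically to the ester on the more hindered oxygen, the 8-hydroxy 11-acetate F11. Immediate propionylation of the free secondary hydroxyl (propanoic anhydride, DMAP, 0 °C) gives 32.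

## Further compounds
F1 | step 14 | α-bromo ester of 16 (bromine on the carbon α to the tert-butyl ester) | CC1(C)O[Si](C(C)(C)C)(C(C)(C)C)O[C@H](C[C@H](C)C(Br)C(=O)OC(C)(C)C)[C@@H]1CC=C
F2 | step 14 | secondary ozonide of F1 | CC1(C)O[Si](C(C)(C)C)(C(C)(C)C)O[C@H](C[C@H](C)C(Br)C(=O)OC(C)(C)C)[C@@H]1CC2OCOO2
F3 | step 14 | α-bromo ester aldehyde (C5 aldehyde) | CC1(C)O[Si](C(C)(C)C)(C(C)(C)C)O[C@H](C[C@H](C)C(Br)C(=O)OC(C)(C)C)[C@@H]1CC=O
F4 | step 14 | cyclic β-hydroxy ester (C5 carbinol, CO2t-Bu on C1, silylene-protected) | CC1(C)O[Si](C(C)(C)C)(C(C)(C)C)O[C@@H]2C[C@H](C)C(C(=O)OC(C)(C)C)C(O)C[C@H]12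
F5 | step 15 | 2-nitrobut-1-ene | C=C(CC)[N+](=O)[O-]
F6 | step 15 | C1-(2-nitrobutyl) β-keto ester | CC1(C)O[Si](C(C)(C)C)(C(C)(C)C)O[C@@H]2C[C@H](C)C(CC(CC)[N+](=O)[O-])(C(=O)OC(C)(C)C)C(=O)C[C@H]12
F7 | step 15 | trimethylsilyl ester corresponding to F6 | CC1(C)O[Si](C(C)(C)C)(C(C)(C)C)O[C@@H]2C[C@H](C)C(CC(CC)[N+](=O)[O-])(C(=O)O[Si](C)(C)C)C(=O)C[C@H]12
F8 | step 15 | β-keto acid corresponding to F6 | CC1(C)O[Si](C(C)(C)C)(C(C)(C)C)O[C@@H]2C[C@H](C)C(CC(CC)[N+](=O)[O-])(C(=O)O)C(=O)C[C@H]12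
F9 | step 15 | (1R,7S,8R,10S)-1-(2-nitrobutyl) silylene-protected cycloheptanone | CC1(C)O[Si](C(C)(C)C)(C(C)(C)C)O[C@@H]2C[C@H](C)[C@@H](CC(CC)[N+](=O)[O-])C(=O)C[C@H]12
F10 | step 21 | cyclic ethyl orthoacetate of diol 30 (O8 and O11 bridged) | CCOC1(C)O[C@@H]2C[C@H](C)[C@H]3CC(=O)C(C)=C3C[C@@H]2C(C)(C)O1
F11 | step 21 | (1R,7S,8R,10S)-11-acetoxy-8-hydroxyguai-4-en-3-one | O[C@@H]1C[C@H](C)[C@H]2CC(=O)C(C)=C2C[C@@H]1C(C)(C)OC(C)=O
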